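**Assumption (chemistry):** the anomeric configuration at C14 in 6, 9 and 11 is left open, because it is erased by ionisation in step 6. The organometallic reagents 8, 13 and 14 are made in the flask and are not counted as separate steps.

## Analysis of the target

The target 16 is the hexadecanoate of a C19 chain, numbered from the vinyl carbon C1. O1 bridges C11 and C14, so C11–C12–C13–C14–O1 form a 2,3,5-trisubstituted oxolane. C10, exocyclic on C11, carries the ester; C13 carries a free hydroxyl; C14 carries the pentyl terminus C15–C19.

There are four stereocentres: 10R, 11R, 13S and 14S. On the ring the C13 hydroxyl and the C14 pentyl group are cis, the C11 side chain is trans to both, and the C10 oxygen is threo to O1 across C10–C11.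

The sensitive functions are the terminal C1=C2 alkene, which excludes catalytic hydrogenation and late electrophilic oxidants, and the ester. The ester must sit on C10 while the equally secondary C13 hydroxyl stays free, so the route itself has to tell the two oxygens apart. Beyond these oxygens the molecule is hydrocarbon, with nothing in either chain to steer bond formation, and the 13,14-cis relationship is the sterically less natural one.

The strategy rests on one feature. C11 (R) and C13 (S) are carbinol carbons of opposite sense on either side of the C12 methylene. O–C11–C12–C13–O, closed through C10 and C14, is the skeleton of cis-cyclopent-4-ene-1,3-diol with C10 and C14 as the alkene carbons. Cleaving that alkene puts carbonyl groups on exactly the two carbons that must receive the alkyl chains, and the C11 oxygen can capture C14, and only C14, as ring oxygen O1.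

## Retrosynthetic reasoning

**16 to 15 (C13–O unmasking).** The last operation only frees the C13 hydroxyl of benzyl ether 15. The C13 oxygen stays etherified until the end because that is what distinguishes it from the C10 oxygen during acylation, and because an ether next to C14 neither participates nor migrates. The forward step must remove a benzyl group without hydrogen, so a Lewis-acid cleavage is planned.

**15 to 11 and 14 (C14–C15).** C14 is bound to the ring oxygen, so it is a latent oxocarbenium carbon, and the pentyl group has no function that would suggest another cut. Breaking C14–C15 leads to the anomeric ester 11 and dipentylzinc 14, which comes from bromide 12 through Grignard reagent 13. The forward reaction must place pentyl cis to the C13 benzyloxy group and trans to the C11 side chain.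

**11 to 9 and 10 (two acyl C–O bonds).** Both esters of 11 are cut back to lactol diol 9 and acid chloride 10. One acylation installs the ester that stays on C10 and also turns the anomeric hydroxyl into a leaving group. No separate activation of C14 and no selective protection of C10 are needed.

**9 to 6 and 8 (C9–C10).** C10 is a carbinol carbon next to the ring oxygen, so the simplest polar cut is between C9 and C10. This gives the α-alkoxy aldehyde 6 and Grignard reagent 8, made from bromide 7. The forward addition must be chelation-controlled through O1 to give 10R, and it must spare the hemiacetal carbon C14.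

**6 to 3 (O1–C14, and reconnection of C10 with C14).** Opening the lactol of 6 gives hydroxy dialdehyde 5. Joining its two carbonyl carbons as an alkene gives cyclopentenol 3, by way of ozonide 4 in the forward sense. This cut is chosen because it accounts for C11 and C13 together and because cleavage of the ring differentiates C10 from C14 without a selective reagent. Only the C11 oxygen is free, and it can reach only C14.

**3 to 2 to 1 (protecting-group exchange).** Alcohol 3 carries its free hydroxyl on C11 and its ether on C13. The commercial, enzymatically desymmetrised monoacetate 1 has the opposite pattern: acetate on the future C11, free hydroxyl on the future C13. Benzylation to 2 followed by acetate removal therefore delivers 3 in the required enantiomeric series.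

## Alternatives that were turned down

**Alternative 1:** The ring carbons are traced back to a four-membered ring by cutting C12–C13 and C11–C14, with O1 inserted later.

- Forward key step: dichloroketene A3 adds in a [2+2] cycloaddition across the Z-enol ether A2, whose oxygen carries a chiral 1-arylethyl group, to give cyclobutanone A1. Dechlorination and Baeyer–Villiger oxidation, with migration of the more substituted C14, would then give lactone A4, in which C11 is the carbonyl carbon.
- For it: the cycloaddition is suprafacial on the enol ether, so the cis relationship of the C13 oxygen and the C14 pentyl group follows from the Z geometry, and the auxiliary selects the face. This fixes the 13,14-cis pair more securely than an oxocarbenium alkylation, and on that point this alternative is the stronger one.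
- Against it: A4 holds two of the four stereocentres and none of the C1–C10 chain. C11 must be raised from a lactone carbonyl to a stereocentre trans to pentyl, and C10 must be built next to it. That needs a C–C bond formation at the lactone, a stereoselective reduction and a separate construction of the C10 carbinol. The auxiliary is a resolved alcohol that has to be made, attached through a multi-step enol ether synthesis and cleaved again.
- Comparison: the sequence would be well over ten steps. The chosen route accepts more risk at C14 but obtains C11 and C13 ready-made, differentiates C10 from C14 in one operation and needs seven steps.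

**Alternative 2:** O1–C11 and the C10–O bond are cut, leading to the acyclic dienol A6, a bis-homoallylic alcohol with an E C10=C11 alkene.

- Forward key step: a rhenium(VII) oxo reagent converts the C14 hydroxyl of A6 into a perrhenate ester. Oxygen and an oxo ligand add syn across the alkene, forming O1–C11 and C10–O on the same face and giving the 2,5-trans oxolane A5 with a free C10 hydroxyl.
- For it: C10 and C11 are created together and stereospecifically, since syn addition to an E alkene can only give the threo pair. That is stronger than a chelation-controlled Grignard addition. The C10 hydroxyl also emerges free while C13 is silylated, so only acylation and desilylation remain, two steps against four after the key step of the chosen route.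
- Against it: all stereochemical information must first be built into A6. C13 and C14 form a syn diol with one oxygen silylated and one free, and the E alkene sits two carbons away. That requires an asymmetric oxidation, a selective protection and at least two C–C bond formations, roughly twice the work needed to reach 3. The trans selectivity depends on the arrangement of the perrhenate ester over the alkene, and a bulky silyloxy group directly next to the carbinol perturbs that arrangement. The acidic medium also invites silyl migration between the C13 and C14 oxygens, which would stall the cyclisation.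
- Comparison: the chosen route offers ring stereocentres from a commercial enantiopure compound and a three-step path to the key substrate.

**Alternative 3:** C11–C12 and O1–C14 are cut. The ring is assembled from allylsilane A8 (C12–C14 with the pentyl group attached) and α-benzyloxy aldehyde A9 (C1–C11).

- Forward key step: under a chelating tin(IV) Lewis acid the alkene terminus of A8 attacks the chelated aldehyde anti to silicon. Silicon bridges the resulting cation and shifts to C13, and the aldehyde oxygen closes on C14 to give oxolane A7.
- For it: this is the most convergent plan. Both chains are in place before the ring forms, and one step makes a C–C bond, the ring and three ring stereocentres. In convergence it is clearly stronger than the linear chosen route.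
- Against it: the bridged cation is opened anti, so silicon on C13 ends trans to the C14 pentyl group, as in A7. A stereoretentive C–Si oxidation therefore gives the C13 epimer of what is needed, and an inversion must follow. Oxidising an aryldimethylsilyl group requires electrophilic removal of the aryl group and a peroxide, neither of which is likely to spare the terminal alkene. A8 and A9 are both non-commercial and enantiopure, each needing its own asymmetric synthesis, and the C10 benzyl ether must still be exchanged for the palmitate with the alkene present.
- Comparison: the chosen route has the C13 oxygen in place with the right configuration from the first compound and needs no C–Si oxidation.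

Key step: step 3

## Route

**Step 1**
Reactants: 1 (1S,4R)-cis-4-acetoxycyclopent-2-en-1-ol
Product: 2 (1R,4S)-4-(benzyloxy)cyclopent-2-en-1-yl acetate
Conditions: BnOC(=NH)CCl3 (1.5 equiv), TfOH (5 mol %), CH2Cl2/cyclohexane 1:2, 0 °C to rt
Reagents that add atoms: benzyl 2,2,2-trichloroacetimidate, N=C(OCc1ccccc1)C(Cl)(Cl)Cl
Why: Acid-catalysed O-benzylation with a trichloroacetimidate: the free hydroxyl is alkylated without forming an alkoxide, so the acetate cannot migrate across the cis-dioxygenated ring, a shift that would interconvert the enantiomers. No stereocentre is touched; the descriptors change only because numbering now starts at the acetate carbon.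

**Step 2**
Reactants: 2 (1R,4S)-4-(benzyloxy)cyclopent-2-en-1-yl acetate
Product: 3 (1R,4S)-4-(benzyloxy)cyclopent-2-en-1-ol
Conditions: K2CO3 (0.2 equiv), MeOH, 0 °C to rt
Reagents that add atoms: none
Why: Base-catalysed transesterification (methanolysis) of the allylic acetate; the benzyl ether is inert and, with the second oxygen etherified, acyl migration is no longer possible, so both carbinol centres keep their configuration.

**Step 3**
Reactants: 3 (1R,4S)-4-(benzyloxy)cyclopent-2-en-1-ol
Product: 6 (2R,4S)-4-(benzyloxy)-5-hydroxyoxolane-2-carbaldehyde (anomeric mixture), via secondary ozonide 4 (not isolated), via hydroxy dialdehyde 5 (not isolated)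
Conditions: O3/O2, CH2Cl2, −78 °C (Sudan III end point); then PPh3 (1.1 equiv), −78 °C to rt; rapid silica plug, used at once
Reagents that add atoms: ozone, [O-][O+]=O
Why: Ozone adds to the strained cis-alkene of 3 by 1,3-dipolar cycloaddition; the primary ozonide fragments to a carbonyl oxide and an aldehyde, which recombine to the secondary ozonide 4 (Criegee mechanism). Triphenylphosphine reduces the peroxide bridge and releases the 1,5-dialdehyde 5, in which the free C11 hydroxyl adds to the C14 carbonyl to give lactol 6. The closest known reaction type is the ozonolytic cleavage of 4-oxygenated cyclopentenes to furanose lactols (carbocycle to deoxypentofuranose). The oxolane closes by a 5-exo-trig hemiacetalisation that forms O1–C14; the only other carbonyl, C10, is adjacent to C11 and would require a three-membered ring. No stereocentre of the target is set here: C11 and C13 are carried over from 3 unchanged, and the new anomeric centre C14 forms as a mixture that is erased by ionisation in step 6. The selectivity needed is site selectivity of lactol formation, and the substrate secures it, because the C13 oxygen is blocked as its benzyl ether and the C11 oxygen can reach C14 only. Chemoselectivity for the alkene over the benzyl ether rests on the far faster addition of ozone to the alkene than its attack on a benzylic C–H bond or an unactivated arene at −78 °C, with the indicator dye marking the end point. The two ends of the former meso ring thus emerge differentiated, C10 as a free aldehyde and C14 as a masked one.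

**Step 4**
Reactants: 6 (2R,4S)-4-(benzyloxy)-5-hydroxyoxolane-2-carbaldehyde (anomeric mixture); 7 9-bromonon-1-ene
Product: 9 (3S,5R)-3-(benzyloxy)-5-[(1R)-1-hydroxydec-9-en-1-yl]oxolan-2-ol (anomeric mixture), via non-8-enylmagnesium bromide 8 (not isolated)
Conditions: 7, Mg, Et2O, rt to reflux (gives 8); 6, MgBr2·OEt2 (1.5 equiv), CH2Cl2, −78 °C, then 8 (2.3 equiv), −78 to −40 °C; aq NH4Cl
Reagents that add atoms: magnesium, [Mg] (ends in 8, not in 9)
Why: Chelation-controlled Grignard addition (Cram chelate model): magnesium bridges the C10 carbonyl oxygen and ring oxygen O1, and 8 attacks the aldehyde face next to the C11 hydrogen, away from C12, which gives the 10R (threo) carbinol. One equivalent of 8 is consumed by the anomeric hydroxyl; the resulting magnesium lactolate should stay closed at low temperature, so C14 is protected in the flask while C10 reacts.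

**Step 5**
Reactants: 9 (3S,5R)-3-(benzyloxy)-5-[(1R)-1-hydroxydec-9-en-1-yl]oxolan-2-ol (anomeric mixture); 10 hexadecanoyl chloride (palmitoyl chloride)
Product: 11 (3S,5R)-3-(benzyloxy)-5-[(1R)-1-(hexadecanoyloxy)dec-9-en-1-yl]oxolan-2-yl hexadecanoate (anomeric mixture)
Conditions: 10 (2.5 equiv), pyridine, DMAP (0.1 equiv), CH2Cl2, 0 °C to rt
Reagents that add atoms: none
Why: DMAP-catalysed acylation of both hydroxyls with the acid chloride: the C10 ester is the one kept in the target and the anomeric ester is the leaving group of step 6, so one operation installs the palmitate and activates C14. No stereocentre is changed.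

**Step 6**
Reactants: 11 (3S,5R)-3-(benzyloxy)-5-[(1R)-1-(hexadecanoyloxy)dec-9-en-1-yl]oxolan-2-yl hexadecanoate (anomeric mixture); 12 1-bromopentane
Product: 15 (1R)-1-[(2R,4S,5S)-4-(benzyloxy)-5-pentyloxolan-2-yl]dec-9-en-1-yl hexadecanoate, via pentylmagnesium bromide 13 (not isolated), via dipentylzinc 14 (not isolated)
Conditions: 12, Mg, Et2O (gives 13); ZnCl2 (0.5 equiv), Et2O, 0 °C to rt, then 1,4-dioxane, filtration under Ar (gives 14); 11, 14 (2.5 equiv), TMSOTf (1.5 equiv), CH2Cl2, −78 to −40 °C; aq NH4Cl
Reagents that add atoms: magnesium, [Mg] (ends in 13 only); zinc chloride, Cl[Zn]Cl (zinc ends in 14 only)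
Why: Lewis-acid-promoted substitution of an anomeric ester by a dialkylzinc (oxocarbenium C-glycosylation): TMSOTf ionises the C14 palmitate and 14, made by Grignard formation and transmetalation, transfers a pentyl group to the cyclic oxocarbenium ion, while the C10 ester and the alkene are inert to the zinc reagent. By the inside-attack model for five-membered oxocarbenium ions the benzyloxy group on C13 sits pseudoequatorial in the reacting envelope and the nucleophile enters on the face cis to it, which is also the face remote from the C11 side chain, so 14S is expected.

**Step 7**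
Reactants: 15 (1R)-1-[(2R,4S,5S)-4-(benzyloxy)-5-pentyloxolan-2-yl]dec-9-en-1-yl hexadecanoate
Product: 16 (1R)-1-[(2R,4S,5S)-4-hydroxy-5-pentyloxolan-2-yl]dec-9-en-1-yl hexadecanoate (target)
Conditions: BCl3 (3 equiv), C6HMe5 (5 equiv), CH2Cl2, −78 °C; MeOH, then H2O
Reagents that add atoms: none
Why: Lewis-acid debenzylation with a cation scavenger: BCl3 ionises the benzylic C–O bond and pentamethylbenzene traps the benzyl cation by Friedel–Crafts alkylation, conditions under which the terminal alkene, the ester and the oxolane should survive at −78 °C, whereas hydrogenolysis would saturate C1=C2. The C13–O bond is not broken, so its configuration is retained.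

## Compound list

1 | (1S,4R)-cis-4-acetoxycyclopent-2-en-1-ol | CC(=O)O[C@@H]1C[C@H](O)C=C1 | starting material
2 | (1R,4S)-4-(benzyloxy)cyclopent-2-en-1-yl acetate | CC(=O)O[C@@H]1C[C@H](OCc2ccccc2)C=C1 | intermediate
3 | (1R,4S)-4-(benzyloxy)cyclopent-2-en-1-ol | O[C@@H]1C[C@H](OCc2ccccc2)C=C1 | intermediate
4 | (2R,4S)-4-(benzyloxy)-6,7,8-trioxabicyclo[3.2.1]octan-2-ol (secondary ozonide; bridgehead configuration not defined) | O[C@@H]1C[C@H](OCc2ccccc2)C2OOC1O2 | intermediate (not isolated)
5 | (2S,4R)-2-(benzyloxy)-4-hydroxypentanedial | O=C[C@H](O)C[C@H](OCc1ccccc1)C=O | intermediate (not isolated)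
6 | (2R,4S)-4-(benzyloxy)-5-hydroxyoxolane-2-carbaldehyde (anomeric mixture) | O=C[C@H]1C[C@H](OCc2ccccc2)C(O)O1 | intermediate
7 | 9-bromonon-1-ene | C=CCCCCCCCBr | starting material
8 | non-8-en-1-ylmagnesium bromide | C=CCCCCCCC[Mg]Br | intermediate (not isolated)
9 | (3S,5R)-3-(benzyloxy)-5-[(1R)-1-hydroxydec-9-en-1-yl]oxolan-2-ol (anomeric mixture) | C=CCCCCCCC[C@@H](O)[C@H]1C[C@H](OCc2ccccc2)C(O)O1 | intermediate
10 | hexadecanoyl chloride (palmitoyl chloride) | CCCCCCCCCCCCCCCC(=O)Cl | starting material
11 | (3S,5R)-3-(benzyloxy)-5-[(1R)-1-(hexadecanoyloxy)dec-9-en-1-yl]oxolan-2-yl hexadecanoate (anomeric mixture) | C=CCCCCCCC[C@@H](OC(=O)CCCCCCCCCCCCCCC)[C@H]1C[C@H](OCc2ccccc2)C(OC(=O)CCCCCCCCCCCCCCC)O1 | intermediate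
12 | 1-bromopentane | CCCCCBr | starting material
13 | pentylmagnesium bromide | CCCCC[Mg]Br | intermediate (not isolated)
14 | dipentylzinc | CCCCC[Zn]CCCCC | intermediate (not isolated)
15 | (1R)-1-[(2R,4S,5S)-4-(benzyloxy)-5-pentyloxolan-2-yl]dec-9-en-1-yl hexadecanoate | C=CCCCCCCC[C@@H](OC(=O)CCCCCCCCCCCCCCC)[C@H]1C[C@H](OCc2ccccc2)[C@H](CCCCC)O1 | intermediate
16 | (1R)-1-[(2R,4S,5S)-4-hydroxy-5-pentyloxolan-2-yl]dec-9-en-1-yl hexadecanoate | C=CCCCCCCC[C@@H](OC(=O)CCCCCCCCCCCCCCC)[C@H]1C[C@H](O)[C@H](CCCCC)O1 | target

## Step count and least certain steps

Total step count: 7. Longest linear sequence: 7 steps (1 to 16). Compounds 7, 10 and 12 enter as side inputs without steps of their own.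

**Step 3 (key step).** The most likely failure is loss of material through over-oxidation or through the instability of the product. Ozone can attack the benzylic C–H bond, and an ozonide next to a free hydroxyl can fragment with loss of carbon. The α-alkoxy aldehyde can epimerise at C11 or oligomerise through hemiacetals when concentrated, so the material entering step 4 may be impure.
Fallback: the cleavage is done in two stages without ozone, setting out from 3. Osmium-catalysed dihydroxylation (OsO4 cat., NMO, acetone/water) should occur on the face opposite the two allylic oxygens and give (1R,2S,3S,4S)-4-(benzyloxy)cyclopentane-1,2,3-triol F1. Glycol cleavage with one equivalent of silica-supported NaIO4 in CH2Cl2 should cut the cis C10/C14 diol, the trans C10/C11 diol on the five-membered ring being much slower to form a cyclic periodate. The dialdehyde 5 so formed closes as before, and the route is rejoined at 6.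

**Step 4.** Two processes threaten it. The first is poor facial selectivity, because Felkin–Anh attack competes with the chelate and the magnesium lactolate also binds the metal. The second is opening of the lactolate, followed by addition at C14.
Fallback: the C10 centre is set by reduction instead of addition, setting out from 9 obtained as a C10 epimer mixture. Dess–Martin periodinane should oxidise both the carbinol and the lactol to (3S,5R)-3-(benzyloxy)-5-(dec-9-enoyl)oxolan-2-one F2. L-Selectride in THF at −78 °C should deliver hydride under Felkin–Anh control, anti to the C11–O1 bond, to give (3S,5R)-3-(benzyloxy)-5-[(1R)-1-hydroxydec-9-en-1-yl]oxolan-2-one F3. DIBAL-H (2.2 equiv, CH2Cl2, −78 °C) reduces the lactone to the lactol, and the route is rejoined at 9.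

**Step 6.** The main risk is insufficient cis selectivity, with pentyl entering trans to the benzyloxy group. Reduction of the oxocarbenium ion by β-hydride transfer from 14 and elimination to a dihydrofuran are further possibilities.
Fallback: the O1–C14 bond is re-formed by electrophilic cyclisation and the chain is completed by alkyl coupling, setting out from 9.
- Wittig methylenation (Ph3P=CH2, THF) should open the lactol to (3S,5R,6R)-3-(benzyloxy)pentadeca-1,14-diene-5,6-diol F4.
- Iodoetherification (I2, NaHCO3, MeCN, 0 °C) should close the ring 5-exo through the C11 hydroxyl. With a terminal alkene the allylic benzyloxy group can lie in the alkene plane, which leads to the 13,14-cis product (1R)-1-[(2R,4S,5R)-4-(benzyloxy)-5-(iodomethyl)oxolan-2-yl]dec-9-en-1-ol F5. The more distant C10 hydroxyl could only close a six-membered ring and should not compete.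
- Acylation with 10 (pyridine, DMAP) gives (1R)-1-[(2R,4S,5R)-4-(benzyloxy)-5-(iodomethyl)oxolan-2-yl]dec-9-en-1-yl hexadecanoate F6.
- Coupling of the primary iodide with lithium dibutylcuprate (Et2O/THF, −40 °C) completes the pentyl group, and the route is rejoined at 15.

**Step 7.** The risk is loss of chemoselectivity: Lewis-acid opening of the oxolane, addition of HCl to the terminal alkene, or cleavage of the ester before the benzyl ether is gone.
Fallback: the C13 oxygen is carried as a 4-methoxybenzyl ether, which is removed oxidatively. This sets out from 1 and repeats the route with the same reagents.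
- 4-Methoxybenzyl trichloroacetimidate with catalytic camphorsulfonic acid gives (1R,4S)-4-[(4-methoxybenzyl)oxy]cyclopent-2-en-1-yl acetate F7.
- Methanolysis gives (1R,4S)-4-[(4-methoxybenzyl)oxy]cyclopent-2-en-1-ol F8.
- Ozonolysis, through the 4-methoxybenzyl ozonide F9 and the 4-methoxybenzyl hydroxy dialdehyde F10, gives the 4-methoxybenzyl lactol aldehyde F11.
- Addition of 8 gives the 4-methoxybenzyl lactol diol F12.
- Acylation with 10 gives the 4-methoxybenzyl bis-palmitate F13.
- Alkylation with 14 gives the 4-methoxybenzyl C-glycoside F14.
- DDQ in CH2Cl2/pH 7 buffer at 0 °C then frees the hydroxyl without touching alkene or ester, and the route is rejoined at 16.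

This ether is not the first choice because it is more sensitive than benzyl to ozone in step 3 and to the Lewis acid in step 6.

## Further compounds

F1 | step 3 | (1R,2S,3S,4S)-4-(benzyloxy)cyclopentane-1,2,3-triol | O[C@@H]1C[C@H](OCc2ccccc2)[C@@H](O)[C@H]1O
F2 | step 4 | (3S,5R)-3-(benzyloxy)-5-(dec-9-enoyl)oxolan-2-one | C=CCCCCCCCC(=O)[C@H]1C[C@H](OCc2ccccc2)C(=O)O1
F3 | step 4 | (3S,5R)-3-(benzyloxy)-5-[(1R)-1-hydroxydec-9-en-1-yl]oxolan-2-one | C=CCCCCCCC[C@@H](O)[C@H]1C[C@H](OCc2ccccc2)C(=O)O1
F4 | step 6 | (3S,5R,6R)-3-(benzyloxy)pentadeca-1,14-diene-5,6-diol | C=CCCCCCCC[C@@H](O)[C@H](O)C[C@H](OCc1ccccc1)C=C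
F5 | step 6 | (1R)-1-[(2R,4S,5R)-4-(benzyloxy)-5-(iodomethyl)oxolan-2-yl]dec-9-en-1-ol | C=CCCCCCCC[C@@H](O)[C@H]1C[C@H](OCc2ccccc2)[C@H](CI)O1
F6 | step 6 | (1R)-1-[(2R,4S,5R)-4-(benzyloxy)-5-(iodomethyl)oxolan-2-yl]dec-9-en-1-yl hexadecanoate | C=CCCCCCCC[C@@H](OC(=O)CCCCCCCCCCCCCCC)[C@H]1C[C@H](OCc2ccccc2)[C@H](CI)O1
F7 | step 7 | (1R,4S)-4-[(4-methoxybenzyl)oxy]cyclopent-2-en-1-yl acetate | CC(=O)O[C@@H]1C[C@H](OCc2ccc(OC)cc2)C=C1
F8 | step 7 | (1R,4S)-4-[(4-methoxybenzyl)oxy]cyclopent-2-en-1-ol | O[C@@H]1C[C@H](OCc2ccc(OC)cc2)C=C1
F9 | step 7 | (2R,4S)-4-[(4-methoxybenzyl)oxy]-6,7,8-trioxabicyclo[3.2.1]octan-2-ol (4-methoxybenzyl ozonide; bridgehead configuration not defined) | O[C@@H]1C[C@H](OCc2ccc(OC)cc2)C2OOC1O2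
F10 | step 7 | (2R,4S)-2-hydroxy-4-[(4-methoxybenzyl)oxy]pentanedial (4-methoxybenzyl hydroxy dialdehyde) | O=C[C@H](O)C[C@H](OCc1ccc(OC)cc1)C=O
F11 | step 7 | (2R,4S)-5-hydroxy-4-[(4-methoxybenzyl)oxy]oxolane-2-carbaldehyde (4-methoxybenzyl lactol aldehyde, anomeric mixture) | O=C[C@H]1C[C@H](OCc2ccc(OC)cc2)C(O)O1
F12 | step 7 | (3S,5R)-5-[(1R)-1-hydroxydec-9-en-1-yl]-3-[(4-methoxybenzyl)oxy]oxolan-2-ol (4-methoxybenzyl lactol diol, anomeric mixture) | C=CCCCCCCC[C@@H](O)[C@H]1C[C@H](OCc2ccc(OC)cc2)C(O)O1
F13 | step 7 | (3S,5R)-5-[(1R)-1-(hexadecanoyloxy)dec-9-en-1-yl]-3-[(4-methoxybenzyl)oxy]oxolan-2-yl hexadecanoate (4-methoxybenzyl bis-palmitate, anomeric mixture) | C=CCCCCCCC[C@@H](OC(=O)CCCCCCCCCCCCCCC)[C@H]1C[C@H](OCc2ccc(OC)cc2)C(OC(=O)CCCCCCCCCCCCCCC)O1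
F14 | step 7 | (1R)-1-{(2R,4S,5S)-4-[(4-methoxybenzyl)oxy]-5-pentyloxolan-2-yl}dec-9-en-1-yl hexadecanoate (4-methoxybenzyl C-glycoside) | C=CCCCCCCC[C@@H](OC(=O)CCCCCCCCCCCCCCC)[C@H]1C[C@H](OCc2ccc(OC)cc2)[C@H](CCCCC)O1
A1 | alternative 1 | (3R,4S)-2,2-dichloro-4-pentyl-3-[(1R)-1-(2,4,6-triisopropylphenyl)ethoxy]cyclobutan-1-one | ClC1(Cl)[C@H](O[C@H](C)c2c(C(C)C)cc(C(C)C)cc2C(C)C)[C@H](CCCCC)C1=O
A2 | alternative 1 | 2-[(1R)-1-{[(1Z)-hept-1-en-1-yl]oxy}ethyl]-1,3,5-triisopropylbenzene | CCCCC/C=C\O[C@H](C)c1c(C(C)C)cc(C(C)C)cc1C(C)C
A3 | alternative 1 | dichloroketene (2,2-dichloroethen-1-one) | ClC(Cl)=C=O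
A4 | alternative 1 | (4S,5S)-5-pentyl-4-[(1R)-1-(2,4,6-triisopropylphenyl)ethoxy]oxolan-2-one | O=C1C[C@H](O[C@H](C)c2c(C(C)C)cc(C(C)C)cc2C(C)C)[C@H](CCCCC)O1
A5 | alternative 2 | (1R)-1-[(2R,4S,5S)-4-(tert-butyldimethylsilyloxy)-5-pentyloxolan-2-yl]dec-9-en-1-ol | C=CCCCCCCC[C@@H](O)[C@H]1C[C@H](O[Si](C)(C)C(C)(C)C)[C@H](CCCCC)O1
A6 | alternative 2 | (6S,7S,9E)-7-(tert-butyldimethylsilyloxy)nonadeca-9,18-dien-6-ol | C=CCCCCCCC/C=C/C[C@H](O[Si](C)(C)C(C)(C)C)[C@@H](O)CCCCC
A7 | alternative 3 | (2S,3R,5R)-5-[(1R)-1-(benzyloxy)dec-9-en-1-yl]-3-[dimethyl(phenyl)silyl]-2-pentyloxolane | C=CCCCCCCC[C@@H](OCc1ccccc1)[C@H]1C[C@@H]([Si](C)(C)c2ccccc2)[C@H](CCCCC)O1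
A8 | alternative 3 | dimethyl[(3R)-oct-1-en-3-yl]phenylsilane | C=C[C@@H](CCCCC)[Si](C)(C)c1ccccc1
A9 | alternative 3 | (2R)-2-(benzyloxy)undec-10-enal | C=CCCCCCCC[C@@H](OCc1ccccc1)C=O
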